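The target is cut at two neighbouring carbons of the benzofuran benzo ring: C5, which carries the propyl tether to ring A (the resorcinol ring), and C4, which carries the prenyl group. Adjacent C4 and C5 are the two termini of a 4,5-benzofuranyne, so one operation assembles three pieces: the aryne, released from 4-iodo-7-methoxybenzofuran-5-yl 4-chlorobenzenesulfonate by iodine–magnesium exchange and sulfonate loss, accepts the ring-A 3-arylpropyl Grignard at C5, and the C4 arylmagnesium so formed is prenylated with prenyl bromide under CuI catalysis. Both hindered aryl–CH2 bonds arise in one pot; demethylation at C7 and MOM removal complete the synthesis.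

Key step: step 12

Remark on the design: iodine, not bromine, sits at C4 of the aryne precursor, because an aryl iodide exchanges with iPrMgCl at −78 °C, where the ortho-magnesiated sulfonate is still intact; a bromide would exchange only at temperatures where the aryne already forms and would be trapped by the exchange reagent.

Assumption: 5-iodovanillin, resorcinol, prenyl bromide and all named reagents are purchased; the target is achiral, so no stereocentre has to be set.

Step 1
Reactants: 1 5-iodovanillin (4-hydroxy-3-iodo-5-methoxybenzaldehyde)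
Product: 4 7-methoxy-1-benzofuran-5-carbaldehyde, via alkynylphenol 2 (not isolated), via 2-silylbenzofuran 3 (not isolated)
Conditions: Me3SiC≡CH (1.5 equiv), Pd(PPh3)2Cl2 (3 mol %), CuI (6 mol %), Et3N, DMF, 65 °C, sealed tube; then TBAF, THF, 50 °C, same pot
Reagents that add atoms: trimethylsilylacetylene, C#C[Si](C)(C)C
Why: Sonogashira coupling at the aryl iodide places the alkyne next to the free phenol, which closes the furan by CuI/amine-promoted 5-endo-dig hydroalkoxylation, and fluoride then removes the C2 silyl group by protodesilylation (Sonogashira–heteroannulation sequence).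

Step 2
Reactants: 4 7-methoxy-1-benzofuran-5-carbaldehyde
Product: 6 7-methoxy-1-benzofuran-5-ol, via aryl formate 5 (not isolated)
Conditions: mCPBA (1.3 equiv), NaHCO3, CH2Cl2, 0 °C → rt; then K2CO3, MeOH, rt
Reagents that add atoms: 3-chloroperoxybenzoic acid, O=C(OO)c1cccc(Cl)c1
Why: Baeyer–Villiger (Dakin-type) oxidation in which the electron-rich aryl group, para to the furan oxygen, should migrate in preference to hydride, after which mild methanolysis releases the phenol from the formate.

Step 3
Reactants: 6 7-methoxy-1-benzofuran-5-ol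
Product: 7 4-iodo-7-methoxy-1-benzofuran-5-ol
Conditions: NIS (1.0 equiv), MeCN, −10 °C → 0 °C
Reagents that add atoms: N-iodosuccinimide, O=C1CCC(=O)N1I
Why: electrophilic aromatic iodination of the phenol, expected at C4 because that carbon is ortho to the hydroxyl, para to the C7 methoxy group and the α-type position next to the ring fusion, whereas C6 is flanked by two oxygen substituents.

Step 4
Reactants: 7 4-iodo-7-methoxy-1-benzofuran-5-ol
Product: 8 4-iodo-7-methoxy-1-benzofuran-5-yl 4-chlorobenzenesulfonate
Conditions: 4-ClC6H4SO2Cl (1.2 equiv), Et3N, DMAP (cat.), CH2Cl2, 0 °C → rt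
Reagents that add atoms: 4-chlorobenzenesulfonyl chloride, O=S(=O)(Cl)c1ccc(Cl)cc1
Why: DMAP-catalysed O-sulfonylation of the phenol; the 4-chlorobenzenesulfonate is chosen because its ortho-magnesiated form persists at −78 °C and eliminates only on warming.

Step 5
Reactants: 9 resorcinol (benzene-1,3-diol, 3 equiv); 10 prenyl bromide (1-bromo-3-methylbut-2-ene)
Product: 11 3-[(3-methylbut-2-en-1-yl)oxy]phenol
Conditions: K2CO3 (1.2 equiv), acetone, reflux
Reagents that add atoms: none
Why: Williamson ether synthesis on a symmetrical diol, where a threefold excess of resorcinol keeps dialkylation low and the surplus is washed out with water.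

Step 6
Reactants: 11 3-[(3-methylbut-2-en-1-yl)oxy]phenol
Product: 12 4-(2-methylbut-3-en-2-yl)benzene-1,3-diol
Conditions: EtOH/H2O (4:1), 140 °C, sealed vessel, argon
Reagents that add atoms: none
Why: aromatic Claisen rearrangement ([3,3]-sigmatropic shift with allyl inversion, then enolisation) should deliver the 1,1-dimethylallyl group to the ortho carbon para to the free hydroxyl, because the other ortho carbon lies between two oxygens and would have to carry a quaternary centre there; the protic medium accelerates the shift so that it runs below the temperatures at which the product isomerises or cyclises.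

Step 7
Reactants: 12 4-(2-methylbut-3-en-2-yl)benzene-1,3-diol
Product: 13 2,4-bis(methoxymethoxy)-1-(2-methylbut-3-en-2-yl)benzene
Conditions: MOMCl (3 equiv), iPr2NEt (4 equiv), CH2Cl2, 0 °C → rt
Reagents that add atoms: chloromethyl methyl ether, COCCl
Why: O-alkylation of both phenols as methoxymethyl acetals, which withstand the organolithium, Grignard and thiolate steps and are removed together by mild acid at the end.

Step 8
Reactants: 13 2,4-bis(methoxymethoxy)-1-(2-methylbut-3-en-2-yl)benzene
Product: 14 1-bromo-2,4-bis(methoxymethoxy)-5-(2-methylbut-3-en-2-yl)benzene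
Conditions: NBS (1.0 equiv), MeCN, 0 °C, dark
Reagents that add atoms: N-bromosuccinimide, O=C1CCC(=O)N1Br
Why: electrophilic aromatic bromination at the one ring carbon that is para to one acetal oxygen, ortho to the other and not flanked on both sides; the monosubstituted alkene should not compete with the doubly activated arene.

Step 9
Reactants: 14 1-bromo-2,4-bis(methoxymethoxy)-5-(2-methylbut-3-en-2-yl)benzene
Product: 16 3-[2,4-bis(methoxymethoxy)-5-(2-methylbut-3-en-2-yl)phenyl]propan-1-ol, via aryllithium 15 (not isolated)
Conditions: n-BuLi (1.05 equiv), THF, −78 °C; then oxetane (3 equiv), BF3·OEt2 (1.5 equiv), −78 °C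
Reagents that add atoms: oxetane, C1COC1
Why: bromine–lithium exchange followed by BF3-promoted ring opening of oxetane by the aryllithium installs the three-carbon chain with its terminal hydroxyl in one operation.

Step 10
Reactants: 16 3-[2,4-bis(methoxymethoxy)-5-(2-methylbut-3-en-2-yl)phenyl]propan-1-ol
Product: 17 1-(3-bromopropyl)-2,4-bis(methoxymethoxy)-5-(2-methylbut-3-en-2-yl)benzene
Conditions: CBr4 (1.3 equiv), PPh3 (1.4 equiv), 2,6-lutidine (0.2 equiv), CH2Cl2, 0 °C
Reagents that add atoms: carbon tetrabromide, BrC(Br)(Br)Br
Why: Appel bromination converts the primary alcohol into the bromide under nearly neutral conditions that leave the acetals and the alkene untouched.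

Step 11
Reactants: 17 1-(3-bromopropyl)-2,4-bis(methoxymethoxy)-5-(2-methylbut-3-en-2-yl)benzene
Product: 18 {3-[2,4-bis(methoxymethoxy)-5-(2-methylbut-3-en-2-yl)phenyl]propyl}magnesium bromide (THF solution, titrated and used directly)
Conditions: Mg turnings (activated with a trace of BrCH2CH2Br), THF, 40 °C, slow addition
Reagents that add atoms: magnesium, [Mg]
Why: oxidative insertion of magnesium into the primary C–Br bond (Grignard formation); slow addition limits Wurtz coupling, and the acetal ethers and the isolated alkene are inert.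

Step 12
Reactants: 8 4-iodo-7-methoxy-1-benzofuran-5-yl 4-chlorobenzenesulfonate; 18 {3-[2,4-bis(methoxymethoxy)-5-(2-methylbut-3-en-2-yl)phenyl]propyl}magnesium bromide (1.5 equiv); 10 prenyl bromide (3 equiv)
Product: 22 5-{3-[2,4-bis(methoxymethoxy)-5-(2-methylbut-3-en-2-yl)phenyl]propyl}-7-methoxy-4-(3-methylbut-2-en-1-yl)-1-benzofuran, via magnesiated sulfonate 19 (not isolated), via 4,5-benzofuranyne 20 (not isolated), via C4 arylmagnesium 21 (not isolated)
Conditions: iPrMgCl (1.05 equiv), THF, −78 °C, 30 min; 18, −78 °C → rt; then CuI (10 mol %), 10, −20 °C → rt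
Reagents that add atoms: none
Why: Iodine–magnesium exchange at C4 of 8 should be complete at −78 °C and give 19, which on warming loses magnesium 4-chlorobenzenesulfonate to form aryne 20; the primary alkyl Grignard 18 then adds across the strained triple bond (carbomagnesiation), forming the C5–CH2 bond and leaving magnesium on C4 (21), and CuI-catalysed allylic substitution on prenyl bromide forms the C4–CH2 bond. The closest known reaction type is the three-component coupling of arynes generated from 2-magnesiated aryl sulfonates with Grignard reagents, followed by copper-catalysed allylation of the resulting arylmagnesium. No ring is closed and no stereocentre is created. The step needs site selectivity in the addition: by analogy with 4,5-indolyne, the five-membered ring fusion should distort the aryne so that C5 is the flatter, more electrophilic carbon and C4 the better carbanion site, and C5 is also the less hindered terminus because C4 lies peri to C3–H; this preference is predicted and not demonstrated for this benzofuranyne. It also needs α-selectivity in the allylation, which the arylcopper intermediate should secure by attacking prenyl bromide at the unsubstituted CH2 terminus, away from the gem-dimethyl carbon. The iodide ensures that no isopropyl Grignard remains when the aryne forms, and the excess of 18 lets it outcompete 19 as the aryne trap.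

Step 13
Reactants: 22 5-{3-[2,4-bis(methoxymethoxy)-5-(2-methylbut-3-en-2-yl)phenyl]propyl}-7-methoxy-4-(3-methylbut-2-en-1-yl)-1-benzofuran
Product: 23 5-{3-[2,4-bis(methoxymethoxy)-5-(2-methylbut-3-en-2-yl)phenyl]propyl}-4-(3-methylbut-2-en-1-yl)-1-benzofuran-7-ol
Conditions: NaSEt (5 equiv), DMF, 120 °C
Reagents that add atoms: none
Why: SN2 demethylation of the aryl methyl ether by thiolate; the acetals, the alkenes and the benzofuran are not electrophilic toward thiolate, and any partial loss of MOM would be harmless because these groups are removed next.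

Step 14
Reactants: 23 5-{3-[2,4-bis(methoxymethoxy)-5-(2-methylbut-3-en-2-yl)phenyl]propyl}-4-(3-methylbut-2-en-1-yl)-1-benzofuran-7-ol
Product: 24 4-{3-[7-hydroxy-4-(3-methylbut-2-en-1-yl)-1-benzofuran-5-yl]propyl}-6-(2-methylbut-3-en-2-yl)benzene-1,3-diol (target)
Conditions: HCl (3 M aq.), MeOH, 40 °C
Reagents that add atoms: none
Why: acid-catalysed acetal cleavage (methanolysis of both MOM ethers); the prenyl group has no neighbouring hydroxyl to cyclise onto, and the monosubstituted vinyl group of the 1,1-dimethylallyl unit is slow to protonate under these mild conditions.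

Compound list

1 | 5-iodovanillin (4-hydroxy-3-iodo-5-methoxybenzaldehyde) | COc1cc(C=O)cc(I)c1O | starting material
2 | 4-hydroxy-3-methoxy-5-[(trimethylsilyl)ethynyl]benzaldehyde | COc1cc(C=O)cc(C#C[Si](C)(C)C)c1O | intermediate
3 | 7-methoxy-2-(trimethylsilyl)-1-benzofuran-5-carbaldehyde | COc1cc(C=O)cc2cc([Si](C)(C)C)oc12 | intermediate
4 | 7-methoxy-1-benzofuran-5-carbaldehyde | COc1cc(C=O)cc2ccoc12 | intermediate
5 | 7-methoxy-1-benzofuran-5-yl formate | COc1cc(OC=O)cc2ccoc12 | intermediate
6 | 7-methoxy-1-benzofuran-5-ol | COc1cc(O)cc2ccoc12 | intermediate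
7 | 4-iodo-7-methoxy-1-benzofuran-5-ol | COc1cc(O)c(I)c2ccoc12 | intermediate
8 | 4-iodo-7-methoxy-1-benzofuran-5-yl 4-chlorobenzenesulfonate | COc1cc(OS(=O)(=O)c2ccc(Cl)cc2)c(I)c2ccoc12 | intermediate
9 | resorcinol (benzene-1,3-diol) | Oc1cccc(O)c1 | starting material
10 | prenyl bromide (1-bromo-3-methylbut-2-ene) | CC(C)=CCBr | starting material
11 | 3-[(3-methylbut-2-en-1-yl)oxy]phenol | CC(C)=CCOc1cccc(O)c1 | intermediate
12 | 4-(2-methylbut-3-en-2-yl)benzene-1,3-diol | C=CC(C)(C)c1ccc(O)cc1O | intermediate
13 | 2,4-bis(methoxymethoxy)-1-(2-methylbut-3-en-2-yl)benzene | C=CC(C)(C)c1ccc(OCOC)cc1OCOC | intermediate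
14 | 1-bromo-2,4-bis(methoxymethoxy)-5-(2-methylbut-3-en-2-yl)benzene | C=CC(C)(C)c1cc(Br)c(OCOC)cc1OCOC | intermediate
15 | [2,4-bis(methoxymethoxy)-5-(2-methylbut-3-en-2-yl)phenyl]lithium | C=CC(C)(C)c1cc([Li])c(OCOC)cc1OCOC | intermediate
16 | 3-[2,4-bis(methoxymethoxy)-5-(2-methylbut-3-en-2-yl)phenyl]propan-1-ol | C=CC(C)(C)c1cc(CCCO)c(OCOC)cc1OCOC | intermediate
17 | 1-(3-bromopropyl)-2,4-bis(methoxymethoxy)-5-(2-methylbut-3-en-2-yl)benzene | C=CC(C)(C)c1cc(CCCBr)c(OCOC)cc1OCOC | intermediate
18 | {3-[2,4-bis(methoxymethoxy)-5-(2-methylbut-3-en-2-yl)phenyl]propyl}magnesium bromide | C=CC(C)(C)c1cc(CCC[Mg]Br)c(OCOC)cc1OCOC | intermediate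
19 | [5-(4-chlorobenzenesulfonyloxy)-7-methoxy-1-benzofuran-4-yl]magnesium chloride | COc1cc(OS(=O)(=O)c2ccc(Cl)cc2)c([Mg]Cl)c2ccoc12 | intermediate
20 | 7-methoxy-4,5-didehydro-1-benzofuran (7-methoxy-4,5-benzofuranyne) | COC1=CC#CC2=C1OC=C2 | intermediate
21 | (5-{3-[2,4-bis(methoxymethoxy)-5-(2-methylbut-3-en-2-yl)phenyl]propyl}-7-methoxy-1-benzofuran-4-yl)magnesium bromide | COc1cc(CCCc2cc(C(C)(C)C=C)c(OCOC)cc2OCOC)c([Mg]Br)c2ccoc12 | intermediate
22 | 5-{3-[2,4-bis(methoxymethoxy)-5-(2-methylbut-3-en-2-yl)phenyl]propyl}-7-methoxy-4-(3-methylbut-2-en-1-yl)-1-benzofuran | COc1cc(CCCc2cc(C(C)(C)C=C)c(OCOC)cc2OCOC)c(CC=C(C)C)c2ccoc12 | intermediate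
23 | 5-{3-[2,4-bis(methoxymethoxy)-5-(2-methylbut-3-en-2-yl)phenyl]propyl}-4-(3-methylbut-2-en-1-yl)-1-benzofuran-7-ol | Oc1cc(CCCc2cc(C(C)(C)C=C)c(OCOC)cc2OCOC)c(CC=C(C)C)c2ccoc12 | intermediate
24 | 4-{3-[7-hydroxy-4-(3-methylbut-2-en-1-yl)-1-benzofuran-5-yl]propyl}-6-(2-methylbut-3-en-2-yl)benzene-1,3-diol (achiral) | C=CC(C)(C)c1cc(CCCc2cc(O)c3occc3c2CC=C(C)C)c(O)cc1O | target

Total step count: 14. Longest linear sequence: 10 steps (steps 5 to 14, from resorcinol); the benzofuran branch (steps 1 to 4) joins at step 12.

Steps most likely to fail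

Step 12. The alkyl Grignard may attack the aryne at C4 instead of C5 and give the transposed substitution pattern. The aryne may also be consumed by the magnesiated sulfonate instead of by 18, or the C4 arylmagnesium may be protonated before it is allylated. The fallback makes the two bonds separately by known reactions and sets out from phenol 6 and Grignard 18. Phenol 6 would be O-alkylated with tert-butyl 2-methylbut-3-en-2-yl carbonate and Pd(PPh3)4 in THF to give 7-methoxy-5-[(2-methylbut-3-en-2-yl)oxy]-1-benzofuran F1. Aromatic Claisen rearrangement of this ether in xylene at 130 °C, expected mainly toward C4 next to the ring fusion, would give 7-methoxy-4-(3-methylbut-2-en-1-yl)-1-benzofuran-5-ol F2. Tf2O and pyridine would convert it into 7-methoxy-4-(3-methylbut-2-en-1-yl)-1-benzofuran-5-yl trifluoromethanesulfonate F3. Grignard 18 would be transmetalated with ZnCl2 to {3-[2,4-bis(methoxymethoxy)-5-(2-methylbut-3-en-2-yl)phenyl]propyl}zinc chloride F4, and Negishi coupling of F3 with F4 (Pd(dppf)Cl2, THF, 50 °C) would come back to the route at compound 22.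

Step 6. The allyl unit may migrate to the carbon between the two oxygens, or the ortho-(1,1-dimethylallyl)phenol may react further by abnormal Claisen isomerisation or by ring closure onto the neighbouring hydroxyl. The fallback builds the quaternary benzylic carbon by cross-coupling and sets out from resorcinol 9. Double protection with MOMCl and iPr2NEt would give 1,3-bis(methoxymethoxy)benzene F5, and NBS in MeCN would give 1-bromo-2,4-bis(methoxymethoxy)benzene F6. α-Arylation of isobutyraldehyde with F6 ([Pd(allyl)Cl]2, dppf, Cs2CO3, dioxane, 80 °C) would give 2-[2,4-bis(methoxymethoxy)phenyl]-2-methylpropanal F7. Wittig methylenation (Ph3PCH3Br, KOtBu, THF) would come back to the route at compound 13.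

Step 2. The peracid may oxidise the furan C2–C3 double bond, or hydride may migrate instead of the aryl group and leave a carboxylic acid. The fallback carries out the oxidation before the furan exists and sets out from 5-iodovanillin 1. Classical Dakin oxidation (H2O2, aqueous NaOH, 0 °C → rt) would give 2-iodo-6-methoxybenzene-1,4-diol F8. The degassed one-pot Sonogashira coupling, cyclisation and desilylation of step 1 would then proceed through 2-methoxy-6-[(trimethylsilyl)ethynyl]benzene-1,4-diol F9 and 7-methoxy-2-(trimethylsilyl)-1-benzofuran-5-ol F10 and come back to the route at compound 6.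

Further compounds

F1 | step 12 | 7-methoxy-5-[(2-methylbut-3-en-2-yl)oxy]-1-benzofuran | COc1cc(OC(C)(C)C=C)cc2ccoc12
F2 | step 12 | 7-methoxy-4-(3-methylbut-2-en-1-yl)-1-benzofuran-5-ol | COc1cc(O)c(CC=C(C)C)c2ccoc12
F3 | step 12 | 7-methoxy-4-(3-methylbut-2-en-1-yl)-1-benzofuran-5-yl trifluoromethanesulfonate | COc1cc(OS(=O)(=O)C(F)(F)F)c(CC=C(C)C)c2ccoc12
F4 | step 12 | {3-[2,4-bis(methoxymethoxy)-5-(2-methylbut-3-en-2-yl)phenyl]propyl}zinc chloride | C=CC(C)(C)c1cc(CCC[Zn]Cl)c(OCOC)cc1OCOC
F5 | step 6 | 1,3-bis(methoxymethoxy)benzene | COCOc1cccc(OCOC)c1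
F6 | step 6 | 1-bromo-2,4-bis(methoxymethoxy)benzene | COCOc1ccc(Br)c(OCOC)c1
F7 | step 6 | 2-[2,4-bis(methoxymethoxy)phenyl]-2-methylpropanal | COCOc1ccc(C(C)(C)C=O)c(OCOC)c1
F8 | step 2 | 2-iodo-6-methoxybenzene-1,4-diol | COc1cc(O)cc(I)c1O
F9 | step 2 | 2-methoxy-6-[(trimethylsilyl)ethynyl]benzene-1,4-diol | COc1cc(O)cc(C#C[Si](C)(C)C)c1O
F10 | step 2 | 7-methoxy-2-(trimethylsilyl)-1-benzofuran-5-ol | COc1cc(O)cc2cc([Si](C)(C)C)oc12
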